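The target in your four earlier runs stands still from the first reading on, inside a scatter of 0.5 percentage points, so those yields tell how the substrate divided, not how fast it went. You asked for a quick number, with the hunch that feeding the reagent slowly is gentler on the substrate; I reckon otherwise.

| flask | substrate | reagent | temperature | remark | time |
|---|---|---|---|---|---|
| green | 0.050 M | 0.075 M | 15 °C | run made earlier |  |
| ochre | 0.050 M | 0.037 M | 26 °C | run made earlier |  |
| teal | 0.050 M | 0.056 M | 15 °C | run made earlier |  |
| blue | 0.025 M | 0.075 M | 26 °C | run made earlier |  |
| noon | 0.050 M | 0.0750 M |  | everything together at the start at 0 °C, warmed to 20 °C at 15 h | 20 h |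
| summer | 0.050 M | 0.0750 M (fed, over 15 h) | 20 °C | all else is in the flask from the start; the feed brings no volume worth counting | 20 h |
| winter | 0.050 M | 0.0750 M | 20 °C | everything together at the start | 20 h |
| dusk | 0.050 M | 0.0750 M (fed, over 15 h) |  | the addition at 0 °C, then warmed to 20 °C; the feed brings no volume worth counting | 20 h |

| green: time / h | green: target / % | ochre: time / h | ochre: target / % | teal: time / h | teal: target / % | blue: time / h | blue: target / % |
|---|---|---|---|---|---|---|---|
| 1.50 | 86.0 | 6.00 | 58.1 | 2.00 | 80.3 | 2.00 | 83.7 |
| 4.00 | 86.0 | 12.0 | 58.8 | 4.00 | 80.9 | 4.00 | 82.7 |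
| 8.00 | 87.3 | 20.0 | 58.6 | 10.0 | 79.8 | 10.0 | 83.4 |
| 20.0 | 86.7 | 25.0 | 57.8 | 25.0 | 80.7 | 25.0 | 81.9 |

(each reading ± 0.5 percentage points)

* the best flask by amount of target, in percent of the substrate charged; "all alike" if 1.5 percentage points covers them all (noon / summer / winter / dusk / all alike)
* amount of target at the end, in percent of the substrate charged, noon
* amount of target at the end, in percent of the substrate charged, summer
* amount of target at the end, in percent of the substrate charged, winter
* amount of target at the end, in percent of the substrate charged, dusk

- the numbers in the tables scatter with a standard deviation of 0.5 points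

Suppose substrate goes to target with the reagent and to a loss without it. The share going to target at any moment is then c(reagent)/(c(reagent)+κ), where κ is the c(reagent) at which substrate splits equally, a selectivity factor with the unit of a concentration. Summed over a run, this gives c(target) + κ ln[c(reagent, start)/(c(reagent, start) − c(target))] = c(substrate, start). Green's last reading gives 0.00771 M at 15 °C. At 26 °C, blue's reading at 4.00 h gives 0.0134 M and ochre's at 20.0 h, on a different charge, 0.0132 M. Since 20 °C lies near the middle, I take the geometric mean of green and blue, 0.0102 M, as the even level there. Summer's feed brings 0.00500 M h⁻¹, so even with no reagent used, c(reagent) needs 2.03 h to reach κ. That is longer than the 1.50 h by which green, colder and with its whole reagent charge in from the start, already stood still, so I expect summer far below winter.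

The forecast names noon as best, with 93% there and 83.7% in winter; for the two fed flasks it gives 68% in dusk and 24% in summer, both called rough, reasoning that the feed keeps the reagent starved, “so substrate decays while waiting”.

The flasks give 93.4% in noon, the best, then 83.7% in winter and 64.6% in dusk. Summer gives 11.8% against the forecast's 24%.

    substrate → intermediate A (k = 1.26 h⁻¹, Ea = 93.0 kJ mol⁻¹)
    substrate + reagent → target (k = 127 M⁻¹ h⁻¹, Ea = 57.0 kJ mol⁻¹)
    reagent + intermediate A ⇌ intermediate B (K = 10.4 M⁻¹, k = 11.7 M⁻¹ h⁻¹, Ea = 49.0 kJ mol⁻¹, ΔH = −17.0 kJ mol⁻¹)
    (constants at 20 °C)

The loss is substrate passing to intermediate A, with a half-life on that path alone of 0.550 h at 20 °C. The 2.03 h reckoned for summer to reach κ, with no reagent counted as used, is 3.69 such half-lives, and summer ended at 11.8%. The neighbour flask, summer with 0.19 M of reagent, is fed at 0.0127 M h⁻¹, so counted the same way it reaches κ in 0.803 h, or 1.46 half-lives. Its target came to 23.0%, twice summer's, while intermediate B held the most of its substrate, at 47.5%.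

The numbers in the tables are simulated with made-up constants, and the scatter is random.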